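Read every flask through one number, then ask what the opposite outcome would need: that was my plan for these runs.

| flask | starting material | partner | time |
|---|---|---|---|
| Thursday's | 0.120 M | 0.120 M |  |
| Sunday's | 0.0480 M | 0.0480 M |  |
| Wednesday's | 0.120 M | 0.360 M |  |
| Monday's | 0.0400 M | 0.0400 M | 120 s |

| run | time / s | [target] / M |
|---|---|---|
| Thursday's run | 9.1 | 0.0105 |
| Thursday's run | 28 | 0.0217 |
| Thursday's run | 53 | 0.0308 |
| Thursday's run | 84 | 0.0413 |
| Thursday's run | 120 | 0.0472 |
| Sunday's run | 9.1 | 0.0017 |
| Sunday's run | 28 | 0.0034 |
| Sunday's run | 53 | 0.0040 |
| Sunday's run | 84 | 0.0087 |
| Sunday's run | 120 | 0.0101 |
| Wednesday's run | 9.1 | 0.0202 |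
| Wednesday's run | 28 | 0.0517 |
| Wednesday's run | 53 | 0.0722 |
| Wednesday's run | 84 | 0.0850 |
| Wednesday's run | 120 | 0.0938 |

(readings scatter by 0.001 M)

- Overall: starting material + partner -> target.
- Constant volume, constant temperature.
- "The second partner" is partner.
- An order is taken over about fifteen percent of the charge, up and down.

- the power of [starting material] that the first rate follows, about the charge of the Thursday's run; measure it at two percent of starting material made into target (one fixed amount of target, the same in the runs compared)
- the power of [partner] that the first rate follows, about the charge of the Thursday's run; measure it at two percent of starting material made into target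
- target in the Monday's run at 120 s, as a share of the starting material charged

Thursday's flask read 5.40 /M at 120 s on what I called the second-order clock, the integrated rate law: target made, integrated over c(starting material) times c(partner). For a one-way step first order in each, it equals rate constant times time.

Wednesday's flask, with c(partner) at 0.360 M, read 5.08 /M, give or take 0.143 /M. A rate indifferent to the partner would have put Wednesday's clock near a third of Thursday's, at 1.80 /M. The reading instead implies a partner power of 0.944.

Sunday's flask read 5.55 /M, give or take 0.696 /M, where a total order of 3 would have given 2.16 /M. So I committed to first order in each.

Wednesday's clock still read lower than Thursday's, with more target made. A straight line through those two flasks reaches 5.73 /M at no target. With that clock, Monday's equal charges give a share of 18.6%.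

The forecast, differing from me on both powers and on Monday's share, gave 1.15, 0.8 and 17.8%, citing “mild saturation in partner”.

The simulation gives 1.0, 1.0 and 19.3%.

    starting material + partner ⇌ target (0.06260 /M/s, 0.003360 /s)

Monday's flask therefore read 5.99 /M on the clock, higher than my 5.73 /M, while Sunday's reading lay 0.106 /M below my line. In Monday's flask the forward step ran from the start on starting material and partner, and the back step ran as target appeared. At 120 s in Monday's flask, the back rate stood at 39.8% of the forward rate.

The numbers in the tables come from a simulation with made-up constants, and the scatter is random.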